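(The earlier runs and the new flask are calculated on assumed constants, noise included.)

For whoever takes over the bench: the winter flask is to be read at 2.0 min, for its target and for how close its dissolved gas stands to saturation.

in all of them: gas phase 33 mM (held)

| flask | substrate | remark | time |
|---|---|---|---|
| winter | 0.10 M | the very flask that is asked about, followed so far |  |
| spring | 0.15 M | run made earlier |  |
| flask | 0.10 M |  | 2.0 min |

- winter (time / s: target / %, substrate / %): 10.0: 2.6, 94.6; 15.0: 7.2, 93.7
- spring (time / s: target / %, substrate / %): 10.0: 3.2, 97.0; 15.0: 5.6, 93.2; 20.0: 8.9, 88.8; 30.0: 13.1, 77.8; 50.0: 20.6, 66.6

(scatter of a reading: 1 percentage point)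

- at the start none of the gas phase is in solution

* amount of target at 2.0 min, in percent of the substrate charged
* concentration of dissolved gas in solution at 2.0 min, in percent of saturation

At 15.0 s the winter flask held 93.7% substrate and 7.2% target. After its start the spring run loses substrate along a nearly straight line, not a slowing curve, which looks like a reaction fed at the pace the gas enters. The reckoning here therefore takes dissolved gas as used on arrival. Spring lost 33.4% of its charge by 50.0 s. That amount per second, set against the smaller winter charge, gives 1.66 min, the charge time: how long the gas takes to feed one charge at that pace. The reading comes later than this, at 1.20 charge times, so expect the substrate near its end and dissolved gas still well short of saturation. Add no substrate: the charge time lengthens with the charge.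

The forecast gives 36% target (12% to 55%) and 85% of saturation (68% to 97%), on the ground that “Gas demand then falls”. The reckoning here parts from it on timing, putting the recovery later.

    gas phase ⇌ dissolved gas, rate k1*(csat - [dissolved gas]) (kL = 0.0343 s⁻¹)
    substrate + dissolved gas → target (k = 1.25 M⁻¹ s⁻¹)
    dissolved gas → decomposed reagent (k = 5.46 × 10⁻⁴ s⁻¹)
    substrate + target → side product (k = 0.0909 M⁻¹ s⁻¹)

The winter flask gives 58.0% target and 56.1% of saturation, with 14% substrate left after those 1.20 charge times. Two steps acting together hold the target at this figure, the gas passage into solution and the step in which substrate consumes target: the run with fast passage gives 82.5%, the run without the side step 77.8%. The neighbour flask charged with 0.060 M has a charge time of 0.998 min, and at 2.00 min it holds 73.8% target.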